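## Analysis of the target

Compound 13 is a 2,6-diaryl-3,7-dioxabicyclo[3.3.0]octan-8-one. A γ-butyrolactone (C6, O7, C8, C1, C5) is cis-fused through C1–C5 to a tetrahydrofuran (C1, C2, O3, C4, C5). C2 carries the 3,4-dihydroxyphenyl ring and C6 the 4-hydroxy-3,5-dimethoxyphenyl ring.

The four contiguous stereocentres are 1R,2S,5S,6S. H1, H2, H5 and H6 lie on one face, so both aryl groups point into the concave side of the folded bicycle. This endo,endo arrangement is the most crowded diastereomer and cannot be expected from equilibration, so every centre must be set kinetically and then left alone.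

The sensitive groups are a catechol and a hindered phenol (oxidation, quinone methide formation under base), two benzylic C–O bonds para to oxygenated arenes (C2–O3 and C6–O7: ionisation under acid, cleavage under forcing hydrogenolysis) and the lactone. The difficulty is less the bond count than placing two aryl groups syn to each other and anti to both ring-fusion hydrogens.

The strategy rests on the lactone ring at the butenolide level. With a C1=C5 double bond, C1 and C5 are the two carbons of an alkyne, C6–O7 is the carbonyl group of an aryl aldehyde and C8 is carbon monoxide. The same double bond flattens the bicycle, so two aryl groups on one face leave the other face open for delivery of hydrogen to C5 and C1.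

## Retrosynthetic reasoning

**13 to 12 (three O–benzyl bonds).** The phenols are masked as benzyl ethers in 12. Free phenols would compete in the Mitsunobu closure and in the metal-mediated steps. Neutral hydrogenolysis as the last step avoids the acid and base that would epimerise C2 or C6.

**12 to 11 (C1–H and C5–H).** Removing the two ring-fusion hydrogens gives the bicyclic butenolide 11. This is the right place to cut because 11 is flat and carries both aryl groups on one face. The forward conjugate reduction must add hydride to C5 from the open face; protonation at C1 can only give the cis-fused lactone. Two stereocentres arise in one operation, and the least stable diastereomer becomes the kinetically natural one.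

**11 to 10 to 9 (O3–C4).** The dihydrofuran is opened at O3–C4 and not at C2–O3, because C4 is primary and not stereogenic. Closure by displacement at C4 leaves the C2–O bond, and hence the C2 configuration, untouched. The two arms are held cis by the ring double bond of diol 10. Diol 10 is the bis-desilylated form of butenolide 9.

**9 to 4 + 6 + 7 (C5–C6, C1–C8, C8–O7).** Cutting these three bonds returns alkyne 4, aldehyde 6 and carbon monoxide 7. No other cut delivers all four carbon arms of the tetrasubstituted double bond in one event. The forward reaction is an oxidative cyclisation on zerovalent nickel followed by carbonylation. It must join the aldehyde carbon to the alkyne carbon bearing the CH2OSi group, set C6 under ligand control, and add across the alkyne in a syn sense.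

**4 to 3 to 1 + 2 (C1–C2).** Propargylic silyl ether 4 comes from alcohol 3, and 3 from enantioselective addition of alkyne 2 to aldehyde 1. This one C–C bond sets the C2 centre at the start. The centre is R in 3 and 4, because the alkynyl group outranks the aryl group; the same spatial arrangement is named 2S in 13.

**6 to 5 (O–benzyl).** Aldehyde 6 is the benzyl ether of syringaldehyde 5.

## Alternatives that were turned down

**Alternative 1: carbenoid C–H insertion.**
- Disconnection: the C1–C2 bond, leaving the monocyclic α-diazo lactone A2 with the C2 benzyl ether on the C4 arm.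
- Forward key step: a dirhodium carboxylate catalyst converts A2 into a carbenoid at C1, which inserts into the ether-activated benzylic C2–H bond and gives the tris(silyl) ether A1 of 13. Buffered fluoride would finish.
- For: insertion next to an ether oxygen is an established reaction type, so this key step stands on firmer ground than step 4 of the chosen route. The cis ring fusion follows from the geometry. The silyl ethers come off without hydrogenolysis, which is a better last step than the one used here.
- Against: A2 must first be made as one enantiomer with H5 and H6 cis, and diazo transfer to a plain lactone needs prior activation, so the sequence before the key step is longer. The insertion must put the C2 aryl group on the concave face next to the C6 aryl group, a preference the transition state may not have. The carbenoid also has other outlets: oxonium ylide formation at O3, a 1,2-hydride shift from C5, and attack on the electron-rich arene.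
- Comparison: alternative 1 is stronger on precedent and on the end game. The chosen route offers a two-step access to its key precursor, full convergence, and a reduction in which both aryl groups direct the reagent to the same face.

**Alternative 2: donor–acceptor cyclopropane opening.**
- Disconnection: C2–O3 and C4–C5, so the tetrahydrofuran is the sum of the C1–C2–C5 unit of cyclopropane A4 and formaldehyde A5.
- Forward key step: a divalent tin Lewis acid activates the aroyl group of A4. The oxygen of A5 attacks C2 opposite to the breaking C2–C5 bond, and the ketone enolate closes on the oxocarbenium carbon to give tetrahydrofuran A3.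
- For: opening with inversion is stereospecific, so C2 is copied from an enantioenriched cyclopropane, and the trans aryl/ester relationship of A4 becomes the cis C1/C2 relationship of 13. The formal (3+2) reaction of such cyclopropanes with aldehydes is a developed class.
- Against: the acceptor pattern is a ketone and a vicinal ester, not a geminal diester, and the aryl donor is attenuated by carbonate groups, so the C2–C5 bond is weakly polarised. Monomeric A5 is awkward to handle. C5 and C1 are formed α to carbonyl groups and can drift from the all-cis arrangement. C6 is not set; ketone reduction under acyclic control, lactonisation and three kinds of deprotection still follow.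
- Comparison: alternative 2 is at least as strong in transferring absolute configuration to C2. The chosen route creates C1 and C5 last, in a bicycle that can only be cis-fused, so no epimerisable intermediate has to survive.

**Alternative 3: furan annulation and dearomatising hydrogenation.**
- Disconnection: C1–C5 and O3–C4 at the furan oxidation level, giving β-keto ester A7 and bromo-1,2-dione A8.
- Forward key step: the enolate of A7 adds through C1 to the central carbonyl C5 of A8, the enol oxygen displaces bromide at C4, and dehydration gives furan A6 (a Feist–Benary-type condensation).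
- For: the condensation is robust, cheap and scalable, has no stereochemical issue and needs no stoichiometric transition metal; on these points alternative 3 is clearly stronger. Syn hydrogenation of one furan face would set the all-cis C1/C2/C5 relationship in one operation.
- Against: the burden moves to the hydrogenation. A 2-aryl furan with two acyl groups must be saturated without cleaving the benzylic C2–O3 bond and without over-reducing the aryl ketone. Because A6 is achiral, the hydrogenation must also be enantioselective, on a substitution pattern for which no catalyst can be counted on. C6 must then still be set by ketone reduction.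
- Comparison: the chosen route reduces one strained enoate double bond with a hydride reagent that leaves benzylic C–O bonds alone. Its absolute configuration comes from a carbonyl addition and a ligand-controlled coupling, not from an arene hydrogenation.

Key step: step 4

Remark (assumption): (S,S)-ProPhenol is taken as the ligand enantiomer that delivers the alkynyl group to the Si face of aldehyde 1; if the sense is the reverse, its mirror image is used.

Remark: the enantiomer of the carbene ligand is chosen so that it pairs in the matched sense with (R)-4 and exposes the Si face of aldehyde 6 to C5.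

## Route

Step 1
Reactants: 1 3,4-bis(benzyloxy)benzaldehyde; 2 tert-butyldimethyl(prop-2-yn-1-yloxy)silane
Product: 3 (R)-1-[3,4-bis(benzyloxy)phenyl]-4-[(tert-butyldimethylsilyl)oxy]but-2-yn-1-ol
Conditions: Me2Zn (3 equiv), (S,S)-ProPhenol [2,6-bis{[(S)-2-(hydroxydiphenylmethyl)pyrrolidin-1-yl]methyl}-4-methylphenol] (10 mol%), Ph3P=O (20 mol%), toluene, 0 °C; aq. NH4Cl
Reagents that add atoms: none
Why: Catalytic asymmetric alkynylation of an aryl aldehyde by a zinc alkynylide held in a dinuclear zinc–aminoalkoxide pocket; Si-face addition sets the carbinol centre as R, and benzyl and silyl ethers are inert to the organozinc.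

Step 2
Reactants: 3 (R)-1-[3,4-bis(benzyloxy)phenyl]-4-[(tert-butyldimethylsilyl)oxy]but-2-yn-1-ol
Product: 4 (R)-1-[3,4-bis(benzyloxy)phenyl]-1,4-bis[(tert-butyldimethylsilyl)oxy]but-2-yne
Conditions: TBSCl, imidazole, DMF, rt
Reagents that add atoms: tert-butyldimethylsilyl chloride, CC(C)(C)[Si](C)(C)Cl
Why: Standard silylation of a secondary alcohol at oxygen, so the stereocentre is not touched; the bulky silyl ether also enlarges the size difference between the two alkyne substituents for step 4.

Step 3
Reactants: 5 syringaldehyde (4-hydroxy-3,5-dimethoxybenzaldehyde)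
Product: 6 4-(benzyloxy)-3,5-dimethoxybenzaldehyde
Conditions: BnBr, K2CO3, DMF, 60 °C
Reagents that add atoms: benzyl bromide, BrCc1ccccc1
Why: Williamson ether synthesis on an acidic, hindered phenol; the aldehyde is not affected by carbonate.

Step 4
Reactants: 4 (R)-1-[3,4-bis(benzyloxy)phenyl]-1,4-bis[(tert-butyldimethylsilyl)oxy]but-2-yne; 6 4-(benzyloxy)-3,5-dimethoxybenzaldehyde; 7 carbon monoxide
Product: 9 (5R)-5-[4-(benzyloxy)-3,5-dimethoxyphenyl]-3-{(R)-[3,4-bis(benzyloxy)phenyl][(tert-butyldimethylsilyl)oxy]methyl}-4-{[(tert-butyldimethylsilyl)oxy]methyl}furan-2(5H)-one, via oxanickelacyclopentene 8 (not isolated)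
Conditions: Ni(cod)2 (1.0 equiv), trans-1,3-bis(2-cyclohexyl-6-methylphenyl)-4,5-diphenyl-4,5-dihydroimidazolium BF4 (1.05 equiv, of the handedness required to give 5R in 9), KOt-Bu (1.0 equiv), toluene, rt; then CO (1 atm), rt
Reagents that add atoms: none
Why: Proposed new method: carbene-ligated zerovalent nickel binds alkyne 4 and aldehyde 6 side by side and couples them oxidatively to the five-membered oxanickelacycle 8 (divalent nickel), forming C5–C6; CO then inserts into the vinyl–nickel bond (C1–C8) and C–O reductive elimination from the six-membered acyl nickel alkoxide closes the lactone (C8–O7). The closest known reaction types are the oxidative cyclisation of alkynes with aldehydes on Ni(cod)2 that underlies nickel-catalysed reductive couplings with chiral carbene ligands, the nickel-mediated carbonylative coupling of imines with alkynes to unsaturated lactams, and the hetero-Pauson–Khand reaction of tethered ynals on Cp2Ti(PMe3)2 or Ru3(CO)12; the intermolecular three-component version leading to a butenolide is the untested part. The lactone ring is closed through a metallacycle as a formal (2+2+1) assembly, its last bond arising by reductive elimination and not by a polar cyclisation. The only new stereocentre, C6, is fixed in the oxidative cyclisation, where the C2-symmetric carbene decides which face of the nickel-bound aldehyde meets C5 (the Si face gives 5R in 9), the existing centre of 4 lying next to nickel as the matched partner. The step needs the aldehyde carbon to bond to the alkyne carbon bearing CH2OTBS; for a carbene of moderate size this is the sterically preferred mode, because the branched CH(OTBS)Ar group avoids the aldehyde aryl ring and takes the nickel-bound carbon, while the two propargylic oxygens cancel electronically. Syn addition across the alkyne places C6 and C8 cis, as the ring requires. Nickel is used in stoichiometric amount and CO is admitted only after the metallacycle has formed, because carbonyl complexes of zerovalent nickel do not return to the cycle.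

Step 5
Reactants: 9 (5R)-5-[4-(benzyloxy)-3,5-dimethoxyphenyl]-3-{(R)-[3,4-bis(benzyloxy)phenyl][(tert-butyldimethylsilyl)oxy]methyl}-4-{[(tert-butyldimethylsilyl)oxy]methyl}furan-2(5H)-one
Product: 10 (5R)-5-[4-(benzyloxy)-3,5-dimethoxyphenyl]-3-{(R)-[3,4-bis(benzyloxy)phenyl](hydroxy)methyl}-4-(hydroxymethyl)furan-2(5H)-one
Conditions: HF·pyridine, pyridine, THF, 0 °C to rt
Reagents that add atoms: none
Why: Fluoride-mediated cleavage of both silyl ethers in a buffered, weakly acidic medium, which avoids γ-deprotonation at C6 (racemisation through the 2-oxidofuran) and ionisation at the benzylic C2; the hydroxymethyl group is trans to C8 across the double bond and cannot translactonise.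

Step 6
Reactants: 10 (5R)-5-[4-(benzyloxy)-3,5-dimethoxyphenyl]-3-{(R)-[3,4-bis(benzyloxy)phenyl](hydroxy)methyl}-4-(hydroxymethyl)furan-2(5H)-one
Product: 11 (2R,6R)-2-[3,4-bis(benzyloxy)phenyl]-6-[4-(benzyloxy)-3,5-dimethoxyphenyl]-3,7-dioxabicyclo[3.3.0]oct-1(5)-en-8-one
Conditions: PPh3, DIAD, THF, 0 °C to rt
Reagents that add atoms: none
Why: Mitsunobu cyclodehydration in which the less hindered primary allylic hydroxyl becomes the alkoxyphosphonium ion and is displaced by the C2 hydroxyl (5-exo-tet SN2 at C4), so the C2–O bond is not broken and C2 keeps its configuration; the two arms are held cis by the ring double bond.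

Step 7
Reactants: 11 (2R,6R)-2-[3,4-bis(benzyloxy)phenyl]-6-[4-(benzyloxy)-3,5-dimethoxyphenyl]-3,7-dioxabicyclo[3.3.0]oct-1(5)-en-8-one
Product: 12 (1R,2S,5S,6S)-2-[3,4-bis(benzyloxy)phenyl]-6-[4-(benzyloxy)-3,5-dimethoxyphenyl]-3,7-dioxabicyclo[3.3.0]octan-8-one
Conditions: Cu(OAc)2·H2O (5 mol%), 1,2-bis(diphenylphosphino)benzene (5 mol%), (EtO)2MeSiH, t-BuOH, toluene, rt
Reagents that add atoms: none
Why: Copper hydride conjugate reduction of an α,β-unsaturated lactone: the phosphine-ligated CuH adds hydride to C5 from the face opposite to both aryl groups, and the enolate is protonated at C1 on the same face because only the cis-fused bicycle is attainable; β-elimination of O3 from the enolate would be the reverse of a 5-endo-trig closure and is stereoelectronically disfavoured, and benzylic C–O bonds and benzyl ethers are inert to the reagent.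

Step 8
Reactants: 12 (1R,2S,5S,6S)-2-[3,4-bis(benzyloxy)phenyl]-6-[4-(benzyloxy)-3,5-dimethoxyphenyl]-3,7-dioxabicyclo[3.3.0]octan-8-one
Product: 13 (1R,2S,5S,6S)-2-(3,4-dihydroxyphenyl)-6-(4-hydroxy-3,5-dimethoxyphenyl)-3,7-dioxabicyclo[3.3.0]octan-8-one
Conditions: H2 (1 atm), 10% Pd/C, EtOAc, rt, stopped when the benzyl ethers are consumed
Reagents that add atoms: none
Why: Hydrogenolysis of aryl benzyl ethers under neutral conditions, which are cleaved much faster than the ring benzylic C–O bonds; no acid or base is present that could epimerise C2 or C6 of the endo,endo product.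

## Compound list

1 | 3,4-bis(benzyloxy)benzaldehyde | O=Cc1ccc(OCc2ccccc2)c(OCc2ccccc2)c1 | starting material
2 | tert-butyldimethyl(prop-2-yn-1-yloxy)silane | C#CCO[Si](C)(C)C(C)(C)C | starting material
3 | (R)-1-[3,4-bis(benzyloxy)phenyl]-4-[(tert-butyldimethylsilyl)oxy]but-2-yn-1-ol | O[C@@H](C#CCO[Si](C)(C)C(C)(C)C)c1ccc(OCc2ccccc2)c(OCc2ccccc2)c1 | intermediate
4 | (R)-1-[3,4-bis(benzyloxy)phenyl]-1,4-bis[(tert-butyldimethylsilyl)oxy]but-2-yne | CC(C)(C)[Si](C)(C)O[C@@H](C#CCO[Si](C)(C)C(C)(C)C)c1ccc(OCc2ccccc2)c(OCc2ccccc2)c1 | intermediate
5 | syringaldehyde (4-hydroxy-3,5-dimethoxybenzaldehyde) | COc1cc(C=O)cc(OC)c1O | starting material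
6 | 4-(benzyloxy)-3,5-dimethoxybenzaldehyde | O=Cc1cc(OC)c(OCc2ccccc2)c(OC)c1 | intermediate
7 | carbon monoxide | [C-]#[O+] | starting material
8 | oxanickelacyclopentene: [trans-1,3-bis(2-cyclohexyl-6-methylphenyl)-4,5-diphenylimidazolidin-2-ylidene]nickel bonded to O7 and C1 of the coupled alkyne–aldehyde unit (divalent nickel, drawn as the monomer; hand of the carbene ligand not drawn) | [Ni]1(=C2N(c3c(C)cccc3C3CCCCC3)C(c3ccccc3)C(c3ccccc3)N2c2c(C)cccc2C2CCCCC2)O[C@H](c2cc(OC)c(OCc3ccccc3)c(OC)c2)C(CO[Si](C)(C)C(C)(C)C)=C1[C@H](O[Si](C)(C)C(C)(C)C)c1ccc(OCc2ccccc2)c(OCc2ccccc2)c1 | intermediate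
9 | (5R)-5-[4-(benzyloxy)-3,5-dimethoxyphenyl]-3-{(R)-[3,4-bis(benzyloxy)phenyl][(tert-butyldimethylsilyl)oxy]methyl}-4-{[(tert-butyldimethylsilyl)oxy]methyl}furan-2(5H)-one | O=C1O[C@H](c2cc(OC)c(OCc3ccccc3)c(OC)c2)C(CO[Si](C)(C)C(C)(C)C)=C1[C@H](O[Si](C)(C)C(C)(C)C)c1ccc(OCc2ccccc2)c(OCc2ccccc2)c1 | intermediate
10 | (5R)-5-[4-(benzyloxy)-3,5-dimethoxyphenyl]-3-{(R)-[3,4-bis(benzyloxy)phenyl](hydroxy)methyl}-4-(hydroxymethyl)furan-2(5H)-one | O=C1O[C@H](c2cc(OC)c(OCc3ccccc3)c(OC)c2)C(CO)=C1[C@H](O)c1ccc(OCc2ccccc2)c(OCc2ccccc2)c1 | intermediate
11 | (2R,6R)-2-[3,4-bis(benzyloxy)phenyl]-6-[4-(benzyloxy)-3,5-dimethoxyphenyl]-3,7-dioxabicyclo[3.3.0]oct-1(5)-en-8-one | O=C1O[C@H](c2cc(OC)c(OCc3ccccc3)c(OC)c2)C2=C1[C@H](OC2)c1ccc(OCc2ccccc2)c(OCc2ccccc2)c1 | intermediate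
12 | (1R,2S,5S,6S)-2-[3,4-bis(benzyloxy)phenyl]-6-[4-(benzyloxy)-3,5-dimethoxyphenyl]-3,7-dioxabicyclo[3.3.0]octan-8-one | COc1cc([C@H]2OC(=O)[C@@H]3[C@H]2CO[C@@H]3c2ccc(OCc4ccccc4)c(OCc4ccccc4)c2)cc(OC)c1OCc1ccccc1 | intermediate
13 | (1R,2S,5S,6S)-2-(3,4-dihydroxyphenyl)-6-(4-hydroxy-3,5-dimethoxyphenyl)-3,7-dioxabicyclo[3.3.0]octan-8-one | COc1cc([C@H]2OC(=O)[C@@H]3[C@H]2CO[C@@H]3c2ccc(O)c(O)c2)cc(OC)c1O | target

## Step count and risk

Total: 8 steps. Longest linear sequence: 7 steps (steps 1, 2, 4, 5, 6, 7, 8); step 3 lies on the side branch.

**Step 4 (key step, new method).** Most likely to go wrong: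
- reversal of the regiochemistry of the oxidative cyclisation if the carbene acts as a large ligand, so that C6 bonds to C1;
- poor facial selectivity at C6 if ligand and substrate are mismatched;
- diversion of the nickel alkoxide by β-hydride elimination (net hydroacylation) or Tishchenko dimerisation of 6;
- capture of nickel by CO before the metallacycle has formed.

Fallback in known chemistry, setting out from 4 and 6 and returning at 9: the alkyne is complexed with Ti(OiPr)4 and two equivalents of i-PrMgCl at −50 °C, the titanium–alkyne complex takes up 6 at its less hindered carbon, and iodine cleaves the remaining vinyl–titanium bond. This should give the (Z)-iodo allylic alcohol F1 as both C6 epimers, which are separated by chromatography. The unwanted epimer is recycled by MnO2 oxidation to the iodo enone F2 and reduction with NaBH4/CeCl3, or with an oxazaborolidine and BH3·SMe2 (Corey–Bakshi–Shibata reduction) if reagent control is effective. Carbonylative lactonisation of the 5R epimer of F1 with PdCl2(PPh3)2 (catalytic), CO (1 atm) and K2CO3 in THF proceeds by insertion of zerovalent palladium into the C–I bond, CO insertion and capture by the C6 hydroxyl, and gives 9.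

**Step 6.** Most likely to go wrong: activation of the secondary benzylic hydroxyl in place of the primary one, which would close the ring with inversion or by ionisation and erode C2; and γ-deprotonation at C6 by the basic betaine. Fallback, setting out from 9 and returning at 11: brief HF·pyridine at 0 °C removes only the primary silyl ether and gives the primary alcohol F3. An Appel reaction (CBr4, PPh3) gives the allylic bromide F4. HF·pyridine at rt frees the C2 hydroxyl to give the bromo alcohol F5, and Ag2O in CH2Cl2 closes the ring by displacement of bromide at C4. The C2–O bond is never activated.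

**Step 7.** Most likely to go wrong: slow hydride transfer to the tetrasubstituted double bond, competing 1,2-reduction of the lactone, or epimerisation at C6 by copper alkoxide before reduction, which would remove the facial bias. Fallback, setting out from 11 and returning at 12: reduction with nickel boride made in the flask from NiCl2·6H2O and NaBH4 in MeOH/THF at 0 °C, a surface-type delivery of hydrogen to the open face; no new compound is involved.

**Step 8.** Most likely to go wrong: over-reduction with hydrogenolytic opening of the benzylic C6–O7 or C2–O3 bond. Fallback, setting out from 12 and returning at 13: Lewis-acid debenzylation with BCl3 and pentamethylbenzene as cation scavenger in CH2Cl2 at −78 °C, which removes aryl benzyl ethers without hydrogen and spares aryl methyl ethers; no new compound is involved.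

**Step 1.** Most likely to go wrong: insufficient enantioselectivity with the electron-rich aldehyde and the oxygenated alkyne. Fallback, setting out from 1 and 2 and returning at 3: the lithium acetylide of 2 (n-BuLi, THF, −78 °C) adds to 1 to give the racemic propargylic alcohol F6. MnO2 oxidises it to the ynone F7. Noyori transfer hydrogenation with RuCl(p-cymene)[(S,S)-TsDPEN] or its mirror image and HCO2H/Et3N, the enantiomer being chosen to give the R alcohol, returns 3.

## Further compounds

F1 | step 4 | (1R,2Z,4R)-1-[4-(benzyloxy)-3,5-dimethoxyphenyl]-4-[3,4-bis(benzyloxy)phenyl]-4-[(tert-butyldimethylsilyl)oxy]-2-{[(tert-butyldimethylsilyl)oxy]methyl}-3-iodobut-2-en-1-ol | O[C@H](c1cc(OC)c(OCc2ccccc2)c(OC)c1)/C(CO[Si](C)(C)C(C)(C)C)=C(I)/[C@H](O[Si](C)(C)C(C)(C)C)c1ccc(OCc2ccccc2)c(OCc2ccccc2)c1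
F2 | step 4 | (2Z,4R)-1-[4-(benzyloxy)-3,5-dimethoxyphenyl]-4-[3,4-bis(benzyloxy)phenyl]-4-[(tert-butyldimethylsilyl)oxy]-2-{[(tert-butyldimethylsilyl)oxy]methyl}-3-iodobut-2-en-1-one | O=C(c1cc(OC)c(OCc2ccccc2)c(OC)c1)/C(CO[Si](C)(C)C(C)(C)C)=C(I)/[C@H](O[Si](C)(C)C(C)(C)C)c1ccc(OCc2ccccc2)c(OCc2ccccc2)c1
F3 | step 6 | (5R)-5-[4-(benzyloxy)-3,5-dimethoxyphenyl]-3-{(R)-[3,4-bis(benzyloxy)phenyl][(tert-butyldimethylsilyl)oxy]methyl}-4-(hydroxymethyl)furan-2(5H)-one | O=C1O[C@H](c2cc(OC)c(OCc3ccccc3)c(OC)c2)C(CO)=C1[C@H](O[Si](C)(C)C(C)(C)C)c1ccc(OCc2ccccc2)c(OCc2ccccc2)c1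
F4 | step 6 | (5R)-5-[4-(benzyloxy)-3,5-dimethoxyphenyl]-3-{(R)-[3,4-bis(benzyloxy)phenyl][(tert-butyldimethylsilyl)oxy]methyl}-4-(bromomethyl)furan-2(5H)-one | O=C1O[C@H](c2cc(OC)c(OCc3ccccc3)c(OC)c2)C(CBr)=C1[C@H](O[Si](C)(C)C(C)(C)C)c1ccc(OCc2ccccc2)c(OCc2ccccc2)c1
F5 | step 6 | (5R)-5-[4-(benzyloxy)-3,5-dimethoxyphenyl]-3-{(R)-[3,4-bis(benzyloxy)phenyl](hydroxy)methyl}-4-(bromomethyl)furan-2(5H)-one | O=C1O[C@H](c2cc(OC)c(OCc3ccccc3)c(OC)c2)C(CBr)=C1[C@H](O)c1ccc(OCc2ccccc2)c(OCc2ccccc2)c1
F0 | step 7 | none | none
F0 | step 8 | none | none
F6 | step 1 | racemic 1-[3,4-bis(benzyloxy)phenyl]-4-[(tert-butyldimethylsilyl)oxy]but-2-yn-1-ol | OC(C#CCO[Si](C)(C)C(C)(C)C)c1ccc(OCc2ccccc2)c(OCc2ccccc2)c1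
F7 | step 1 | 1-[3,4-bis(benzyloxy)phenyl]-4-[(tert-butyldimethylsilyl)oxy]but-2-yn-1-one | O=C(C#CCO[Si](C)(C)C(C)(C)C)c1ccc(OCc2ccccc2)c(OCc2ccccc2)c1
A1 | alternative 1 | (1R,2S,5S,6S)-2-{3,4-bis[(tert-butyldimethylsilyl)oxy]phenyl}-6-{4-[(tert-butyldimethylsilyl)oxy]-3,5-dimethoxyphenyl}-3,7-dioxabicyclo[3.3.0]octan-8-one | COc1cc(cc(OC)c1O[Si](C)(C)C(C)(C)C)[C@H]1OC(=O)[C@@H]2[C@H]1CO[C@@H]2c1ccc(O[Si](C)(C)C(C)(C)C)c(O[Si](C)(C)C(C)(C)C)c1
A2 | alternative 1 | (4S,5S)-4-[({3,4-bis[(tert-butyldimethylsilyl)oxy]phenyl}methoxy)methyl]-5-{4-[(tert-butyldimethylsilyl)oxy]-3,5-dimethoxyphenyl}-3-diazodihydrofuran-2(3H)-one | COc1cc(cc(OC)c1O[Si](C)(C)C(C)(C)C)[C@H]1OC(=O)C(=[N+]=[N-])[C@H]1COCc1ccc(O[Si](C)(C)C(C)(C)C)c(O[Si](C)(C)C(C)(C)C)c1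
A3 | alternative 2 | tert-butyl all-cis-4-[4-(benzyloxy)-3,5-dimethoxybenzoyl]-2-{3,4-bis[(benzyloxycarbonyl)oxy]phenyl}tetrahydrofuran-3-carboxylate (C1, C2 and C5 configured as in 13) | CC(C)(C)OC(=O)[C@H]1[C@@H](c2ccc(OC(=O)OCc3ccccc3)c(OC(=O)OCc3ccccc3)c2)OC[C@H]1C(=O)c1cc(OC)c(OCc2ccccc2)c(OC)c1
A4 | alternative 2 | tert-butyl 2-[4-(benzyloxy)-3,5-dimethoxybenzoyl]-3-{3,4-bis[(benzyloxycarbonyl)oxy]phenyl}cyclopropane-1-carboxylate with the aryl group trans to both carbonyl substituents | CC(C)(C)OC(=O)[C@H]1[C@H](c2ccc(OC(=O)OCc3ccccc3)c(OC(=O)OCc3ccccc3)c2)[C@H]1C(=O)c1cc(OC)c(OCc2ccccc2)c(OC)c1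
A5 | alternative 2 | formaldehyde | C=O
A6 | alternative 3 | methyl 4-[4-(benzyloxy)-3,5-dimethoxybenzoyl]-2-[3,4-bis(benzyloxy)phenyl]furan-3-carboxylate | COC(=O)c1c(C(=O)c2cc(OC)c(OCc3ccccc3)c(OC)c2)coc1-c1ccc(OCc2ccccc2)c(OCc2ccccc2)c1
A7 | alternative 3 | methyl 3-[3,4-bis(benzyloxy)phenyl]-3-oxopropanoate | COC(=O)CC(=O)c1ccc(OCc2ccccc2)c(OCc2ccccc2)c1
A8 | alternative 3 | 1-[4-(benzyloxy)-3,5-dimethoxyphenyl]-3-bromopropane-1,2-dione | O=C(C(=O)CBr)c1cc(OC)c(OCc2ccccc2)c(OC)c1
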